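The question was how much of the charged solid substrate stood as target and solid product at the end, and which change would raise that most.

solid substrate 13 mM; gas 1.5 mM (held); time 40 min
- the target and solid product together standing at 40 min, as a percentage of the solid substrate charged
- the change that raises the amount of target and solid product together at 40 min, in percent of the solid substrate charged most ("none" if none brings more than 2 percentage points) (north-east / north / south / west / none)
- amount of target and solid product together at 40 min, in percent of the solid substrate charged, after south
- north-east: doubling the dissolution coefficient of step 2, all else as stated
- north: doubling the transfer coefficient of step 3, all else as stated
- south: doubling the solubility in step 2, all else as stated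
- west: doubling the dissolution coefficient of step 1, all else as stated
- percentages count the solid substrate that a species holds: one side product A or side product B counts as two
- target is meant together with its solid product
- a step written with two of one species runs at k times the square of its concentration and takes two of it each time
- solid, in amounts per volume of the solution: solid substrate, solid product
- at the start none of reagent is dissolved
- at the start none of the solid substrate is in solution
- run time (flask): 40 min

My first thought was that dissolved substrate simply became target. I doubted this, since two dissolved substrate can pair to side product A, so I counted lifetimes. Dissolved substrate lived 0.0556 min against reagent at saturation, but 0.640 min against pairing even at its solubility, which is longer, so I set pairing aside. Dissolving at its fastest needed 5.14 min, less than the run, so I looked for the loss elsewhere.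

I looked for it in dissolved target, which has two exits. Its excess over solubility lived 1.02 min against crystals, and target lived 6.99 min against solid substrate at half its charge, a pseudo-first-order lifetime, with half the charge taken as my mean for a solid I supposed to fall steadily. The solid's share, the crystal lifetime over the sum of both lifetimes, was 12.7%. Each target lost also takes a solid substrate, so side product B holds two, and the charge lost came to 22.6%. That gave 77.4%.

But target born late meets a solid one crystal lifetime further gone. Counting that, I reached an upper estimate of 84.2%, so I expected my first figure to lie somewhat low.

Doubling the crystal rate cuts the share to 6.80%, while in this reckoning the other changes leave it standing. So I chose north-east, and for south I kept 77.4%.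

The forecast gave 81.6%, north-east and 79.5%, on the ground that “Target overshoots its solubility”. Its yield stands above mine.

    solid substrate ⇌ dissolved substrate, rate k1*(cs1 - [dissolved substrate]) while solid is left; crystals form when [dissolved substrate] > cs1 (cs1 = 1.1 mM, k1 = 2.3 min⁻¹)
    solid product ⇌ target, rate k2*(cs2 - [target]) while solid is left; crystals form when [target] > cs2 (cs2 = 0.25 mM, k2 = 0.98 min⁻¹)
    gas ⇌ reagent, rate k3*(csat - [reagent]) (k3 = 11 min⁻¹, csat = 1.5 mM)
    dissolved substrate + reagent → target (k4 = 12000 L mol⁻¹ min⁻¹)
    2 dissolved substrate → side product A (k5 = 710 L mol⁻¹ min⁻¹)
    solid substrate + target → side product B (k6 = 22 L mol⁻¹ min⁻¹)

The simulation gave 81.6%, 80.2% after south, and north-east as the best change, gaining 5 percentage points against 2.5 points for west. In this flask, at 2.50 min, solid substrate had a half-life of 16 min against side product B, longer than the 5.14 min I had reckoned for dissolving at its fastest, and after 40.0 min side product B held 17.2% of the charge against my 22.6%. In the neighbour flask with 52 mM, the solid's share rises to 36.9%, which leaves 46.1%, and that flask stood at 49.9%.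

The rate constants were set for the occasion; the run is a simulation.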